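**Remark.** Carbon locants C1–C15 follow the chain of the target from the alkyne terminus. Compound 1 is the commercial 1,2-acetonide of (S)-butane-1,2,4-triol. The closed samarium aldol is taken to deliver the axial (9S) carbinol, for the geometric reason given at step 12. Abbreviations: PMB = 4-methoxybenzyl, TBDPS = tert-butyldiphenylsilyl, TBS = tert-butyldimethylsilyl, TES = triethylsilyl.

## Analysis of the target

The target is a C15 dibromo acetogenin on a 2,7-dioxabicyclo[4.2.2]decane: an oxane (O, C6, C7, C8, C9, C10) and an oxocane (O, C7, C8, C9, C10, C11, C12, C13) share the segment C7–C8–C9–C10. It has six stereocentres: 6R, 7R, 9S, 10S, 12S and 13R. On the oxane the C5 chain, O7, Br9 and C11 all lie on one face; in a chair O7 and Br9 would be 1,3-diaxial, and once O7 is tied to C13 the six-membered ring is held as a boat. Across C12–C13 the bromine and the ether oxygen are anti, which is the pattern left by anti addition to a (12E)-alkene. The sensitive groups are two secondary bromides, each β to an ether oxygen (elimination, oxonium-mediated ring contraction), and the (3E)-enyne with a terminal alkyne (electrophilic bromine, strong base, reducing metals). The synthesis is hard because of the bridged eight-membered ether, the syn-diaxial O7/Br9 pair, and the absence of any carbonyl group to work from. The strategy rests on one feature: the ring oxygen joins C6 and C10, and between them C7(O)–C8H2–C9(Br) is an aldol array once Br9 is traced back to oxygen, so cutting C8–C9 leaves a plain dialkyl ether of two α-oxygenated pieces.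

## Retrosynthetic reasoning

**Enyne (33 back to 28).** The C2–C3 and C3=C4 bonds are cut first: 33 comes from silyl enyne 32, 32 from (E)-alkenyl iodide 30 and alkyne 31, and 30 from aldehyde 28 and iodoform 29. The enyne is made last for two reasons. With O7 free, an enyne five atoms away would take up electrophilic bromine in a 1,4-sense and give a bromoallene. A terminal alkyne would also not pass the organolithium, samarium(II) and hydride steps. The gain is a side chain that travels as a silyl-protected C4 alcohol. The forward steps must set the E alkene and couple at sp2 carbon in the presence of two secondary bromides.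

**Oxocane (27 back to 26).** Alcohol 27, the precursor of 28, is cut at O7–C13 and C12–Br to hydroxy alkene 26. The two bonds are anti, so one anti addition across the (12E)-alkene sets C12 and C13 together from an alkene that carries no stereocentre. The forward step must close in the 8-endo mode from an oxygen that sits across the oxane, which needs the boat conformer.

**C9 bromide and C7 carbinol (26 back to 18).** Diol 26 is the desilylated form of bromide 25. The C9 bromide has to be in place before the oxocane is closed, because any oxygen at C9 would reach the bromonium ion in a five-membered closure. The axial C9–Br bond is traced to equatorial carbinol 24 (inversion), and 24 through ester 23 to axial carbinol 22 (second inversion), since the ring closure below delivers the C9 oxygen cis to the C10 chain. The C7 hydroxyl of 20 comes from ketone 19 by hydride addition along the equatorial direction. The silyl groups in 19–25 only keep O7 and O9 apart: O9 is masked while C7 is reduced (19, 20), and O7 while C9 is inverted twice (21–25).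

**Oxane, the key disconnection (18 back to 16).** Hydroxy ketone 18 is cut at C8–C9 to bromo ketone aldehyde 16, through enolate 17. This is the only C–C bond of the oxane whose cleavage leaves both ring-flanking stereocentres (C6, C10) on separate small pieces and uses the C7/C9 oxygens as ketone and aldehyde. Reductive enolate formation from the C–Br bond is regiospecific and needs no base, so neither α-alkoxy centre is at risk. The forward step has to form the ring and set C9.

**C7–C8 (16 back to 12 and 13).** Aldehyde 16 comes from alcohol 15 and this from PMB ether 14; 14 is cut at C7–C8 to Weinreb amide 12 and dibromomethane 13, which supplies C8 with its bromine. The aldehyde is unveiled only after this step because it would not survive a lithium carbenoid.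

**C6–O ether (12 back to 7 and 9).** Amide 12 comes from hydroxy amide 11 and lactone 10. Lactone 10 is cut at the C6–O bond to alcohol 7 and triflate 9, made from hydroxy lactone 8. The lactone carbonyl is C7 and its ring CH2O is C4. Substitution next to the carbonyl runs with inversion, so (S)-8 gives 6R. Both ring-flanking centres thus come from the chiral pool.

**C12=C13 and the C9 protecting group (7 back to 1 and 3).** Alcohol 7 comes from diol 5 through stannylene 6, 5 from acetonide 4, and 4 from aldehyde 2 and sulfone 3; 2 is the oxidation product of 1. The alkene is installed before the union of the halves because it is inert to every step up to 26. This avoids a benzyl-type group on O12 and an oxidation/olefination sequence late in the route.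

## Alternatives that were turned down

**Alternative 1:** The oxocane is made first and cut at C7–C8; the oxane is closed last from O6 across the ring alkene (O6–C10, C9–Br). In the forward key step a tin(IV) Lewis acid ionises a mixed acetal at C7 of an acyclic C7–O–C13 ether. The terminal alkene attacks the oxocarbenium ion through C8 and a proton is lost from C10, which gives the cis-2,8-disubstituted 9Z-oxocene A1.
- For: the eight-membered ring is closed by a cation–olefin reaction that suits medium-ring ethers. The last ring closure is then six-membered and sets C9 and C10 in one anti addition. On closure of the second ring this plan is stronger than the chosen one.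
- Against: O6 can open the bromonium ion at C9 in a 5-exo mode as easily as at C10 in the required 6-endo mode, and nothing in A1 biases against the oxolane. The C12 oxygen must be exchanged for bromine with inversion on a medium ring prone to transannular participation. The precursor needs C6, C12 and C13 from asymmetric synthesis and three orthogonal protecting groups.
- Comparison: step counts are similar. The chosen strategy offers both ring-flanking centres from the chiral pool, C7 and C9 oxygens that are different from the start (ketone and carbinol), and a final closure whose competing mode (7-exo) is inductively disfavoured.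

**Alternative 2:** The oxocane is cut at C12=C13 on an oxane taken from a hexose. In the forward key step, ring-closing metathesis between a 1-ethylvinyl ether on O7 and an allyl group on C10 gives the bridged enol ether A2.
- For: the eight-membered ring is closed through a C=C bond whose position is fixed, so there is no regiochemical choice as in a bromoetherification. On this point it is stronger than the chosen plan. The sugar supplies the oxane stereocentres.
- Against: a trisubstituted enol ether must form by a reversible, strain-sensitive reaction in a bridged ring that forces the oxane into a boat. Hydroboration of A2 adds H and O syn, which puts the C12 oxygen trans to ethyl; bromine must end trans to ethyl, so a simple inversion gives the wrong epimer and an oxidation/reduction detour is needed. The hexose has to be deoxygenated at C8 and extended at both ends.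
- Comparison: this is the longer route. The chosen strategy sets C12 and C13 and closes the ring in one step, and builds the oxane with only the oxygens it needs.

**Alternative 3:** The oxane is cut at O–C10 and comes from a furan, with C6 as the only preformed centre. In the forward key step an electrophilic bromine oxidant in wet solvent converts an (R)-furyl carbinol into the ene-dione, and the C6 hydroxyl closes onto C10 to give hydroxypyranone A3.
- For: this is the shortest access to the oxane and one stereocentre is relayed to C10 and C7. On brevity up to the oxane it is stronger than the chosen plan.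
- Against: A3 is an enone, so C9 is an unfunctionalised alkene carbon. Its heteroatom must be brought in by conjugate oxygenation and reductive opening, which leads to the same β-hydroxy ketone that the chosen route forms directly. The oxidant would also attack the (12E)-alkene that A3 carries, so the chain would have to be attached later at a ketal carbon. The C10 configuration depends on an ionic reduction of the hemiketal and is relayed, not fixed.
- Comparison: the chosen strategy fixes C6 and C10 independently and puts the C9 oxygen in place in the ring-forming step.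

Key step: step 12

## Route

Step 1
Reactants: 1 2-[(4S)-2,2-dimethyl-1,3-dioxolan-4-yl]ethan-1-ol
Product: 2 2-[(4S)-2,2-dimethyl-1,3-dioxolan-4-yl]acetaldehyde
Conditions: Dess–Martin periodinane, CH2Cl2, 0 °C to rt
Reagents that add atoms: none
Why: Dess–Martin oxidation of a primary alcohol; the conditions are neutral, the stereocentre is β to the new carbonyl and the acetonide is untouched.

Step 2
Reactants: 2 2-[(4S)-2,2-dimethyl-1,3-dioxolan-4-yl]acetaldehyde; 3 1-phenyl-5-(propylsulfonyl)-1H-tetrazole
Product: 4 (4S)-2,2-dimethyl-4-[(2E)-pent-2-en-1-yl]-1,3-dioxolane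
Conditions: 3, KHMDS, DME, −60 °C; then 2, −60 °C to rt
Reagents that add atoms: none
Why: Julia–Kocienski olefination; the potassium salt of the phenyltetrazolyl sulfone adds to 2 and collapses by Smiles rearrangement and anti elimination, which should give the (E)-alkene C12=C13; metalating 3 before 2 is added limits β-elimination of the aldehyde, and a minor Z isomer would be removed here.

Step 3
Reactants: 4 (4S)-2,2-dimethyl-4-[(2E)-pent-2-en-1-yl]-1,3-dioxolane
Product: 5 (2S,4E)-hept-4-ene-1,2-diol
Conditions: AcOH/H2O 4:1, 40 °C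
Reagents that add atoms: none
Why: Acid hydrolysis of the isopropylidene acetal; the isolated alkene is inert to aqueous acetic acid.

Step 4
Reactants: 5 (2S,4E)-hept-4-ene-1,2-diol
Product: 7 (2S,4E)-1-[(4-methoxybenzyl)oxy]hept-4-en-2-ol, via dibutylstannylene acetal 6 (not isolated)
Conditions: Bu2SnO, toluene, reflux (Dean–Stark); then PMBCl, Bu4NI (cat.), 90 °C
Reagents that add atoms: 4-methoxybenzyl chloride, COc1ccc(CCl)cc1
Why: Stannylene-acetal-mediated monoalkylation of a 1,2-diol; in 6 the primary oxygen is the more nucleophilic one, so the PMB group goes to the C9 oxygen and the C10 hydroxyl stays free.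

Step 5
Reactants: 8 (3S)-3-hydroxyoxolan-2-one
Product: 9 (3S)-2-oxooxolan-3-yl trifluoromethanesulfonate
Conditions: Tf2O, 2,6-lutidine, CH2Cl2, −78 °C
Reagents that add atoms: trifluoromethanesulfonic anhydride, O=S(=O)(OS(=O)(=O)C(F)(F)F)C(F)(F)F
Why: O-Sulfonylation with retention at the carbinol carbon; the hindered base and low temperature avoid elimination, and the triflate is used without storage.

Step 6
Reactants: 7 (2S,4E)-1-[(4-methoxybenzyl)oxy]hept-4-en-2-ol; 9 (3S)-2-oxooxolan-3-yl trifluoromethanesulfonate
Product: 10 (3R)-3-{[(2S,4E)-1-[(4-methoxybenzyl)oxy]hept-4-en-2-yl]oxy}oxolan-2-one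
Conditions: 7, NaH, THF, 0 °C; then 9, −78 to −20 °C
Reagents that add atoms: none
Why: Williamson-type SN2 displacement of an α-carbonyl triflate by the sodium alkoxide of 7; the adjacent carbonyl accelerates substitution, which runs with inversion and sets C6 as R, while C10 keeps its configuration because it reacts through oxygen.

Step 7
Reactants: 10 (3R)-3-{[(2S,4E)-1-[(4-methoxybenzyl)oxy]hept-4-en-2-yl]oxy}oxolan-2-one
Product: 11 (2R)-4-hydroxy-N-methoxy-N-methyl-2-{[(2S,4E)-1-[(4-methoxybenzyl)oxy]hept-4-en-2-yl]oxy}butanamide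
Conditions: MeNHOMe·HCl, i-PrMgCl, THF, −20 to 0 °C
Reagents that add atoms: N,O-dimethylhydroxylamine hydrochloride, CNOC.Cl
Why: Aminolysis of the lactone by the chloromagnesium amide gives the Weinreb amide and frees O4; the reagent is only weakly basic at this temperature, so the α-alkoxy centre C6 should not epimerise.

Step 8
Reactants: 11 (2R)-4-hydroxy-N-methoxy-N-methyl-2-{[(2S,4E)-1-[(4-methoxybenzyl)oxy]hept-4-en-2-yl]oxy}butanamide
Product: 12 (2R)-4-[(tert-butyldiphenylsilyl)oxy]-N-methoxy-N-methyl-2-{[(2S,4E)-1-[(4-methoxybenzyl)oxy]hept-4-en-2-yl]oxy}butanamide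
Conditions: TBDPSCl, imidazole, DMF, 0 °C to rt
Reagents that add atoms: tert-butyl(chloro)diphenylsilane, CC(C)(C)[Si](Cl)(c1ccccc1)c1ccccc1
Why: Silylation of the primary alcohol; it stops relactonisation, and the TBDPS ether is chosen because it outlasts the selective desilylation of step 16.

Step 9
Reactants: 12 (2R)-4-[(tert-butyldiphenylsilyl)oxy]-N-methoxy-N-methyl-2-{[(2S,4E)-1-[(4-methoxybenzyl)oxy]hept-4-en-2-yl]oxy}butanamide; 13 dibromomethane
Product: 14 (3R)-1-bromo-5-[(tert-butyldiphenylsilyl)oxy]-3-{[(2S,4E)-1-[(4-methoxybenzyl)oxy]hept-4-en-2-yl]oxy}pentan-2-one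
Conditions: 13, MeLi·LiBr, THF/Et2O, −78 °C; then AcOH, −78 °C
Reagents that add atoms: none
Why: Addition of a lithium carbenoid to a Weinreb amide; bromine–lithium exchange on 13 gives bromomethyllithium in the presence of 12, and the chelated tetrahedral adduct is stable at −78 °C and releases the bromomethyl ketone only on protonation, so no second addition occurs.

Step 10
Reactants: 14 (3R)-1-bromo-5-[(tert-butyldiphenylsilyl)oxy]-3-{[(2S,4E)-1-[(4-methoxybenzyl)oxy]hept-4-en-2-yl]oxy}pentan-2-one
Product: 15 (3R)-1-bromo-5-[(tert-butyldiphenylsilyl)oxy]-3-{[(2S,4E)-1-hydroxyhept-4-en-2-yl]oxy}pentan-2-one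
Conditions: DDQ, CH2Cl2/pH 7 buffer, 0 °C
Reagents that add atoms: none
Why: Oxidative cleavage of the PMB ether by DDQ; the bromo ketone, the silyl ether and the isolated alkene are inert, and the buffer keeps the medium neutral.

Step 11
Reactants: 15 (3R)-1-bromo-5-[(tert-butyldiphenylsilyl)oxy]-3-{[(2S,4E)-1-hydroxyhept-4-en-2-yl]oxy}pentan-2-one
Product: 16 (2S,4E)-2-{[(3R)-1-bromo-5-[(tert-butyldiphenylsilyl)oxy]-2-oxopentan-3-yl]oxy}hept-4-enal
Conditions: Dess–Martin periodinane, CH2Cl2, 0 °C to rt
Reagents that add atoms: none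
Why: Dess–Martin oxidation; the non-basic conditions leave the bromomethyl ketone intact and do not epimerise the α-alkoxy aldehyde, which is used without purification.

Step 12
Reactants: 16 (2S,4E)-2-{[(3R)-1-bromo-5-[(tert-butyldiphenylsilyl)oxy]-2-oxopentan-3-yl]oxy}hept-4-enal
Product: 18 (2R,5S,6S)-2-{2-[(tert-butyldiphenylsilyl)oxy]ethyl}-5-hydroxy-6-[(2E)-pent-2-en-1-yl]oxan-3-one, via samarium(III) enolate 17 (not isolated)
Conditions: SmI2 (2.2 equiv), THF, −78 °C, slow addition of 16; then pH 7 buffer
Reagents that add atoms: none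
Why: Two single-electron transfers from SmI2 cleave the C8–Br bond of 16 and give the samarium(III) enolate 17 regiospecifically at C8 under neutral conditions, so the α-alkoxy centres C6 and C10 keep their configuration. The enolate carbon C8 then adds to the C9 aldehyde across the ether oxygen; the closest known reaction type is the SmI2-promoted intramolecular Reformatsky-type aldol of α-halo ketones and esters with aldehydes. The oxane closes in the 6-(enolendo)-exo-trig mode, which is stereoelectronically allowed. Samarium(III) bridges the enolate oxygen and the aldehyde oxygen in a closed Zimmerman–Traxler array fused to the forming chair, and this is only possible when the aldehyde oxygen is gauche to C7, that is axial on the new ring; an equatorial oxygen would be anti to C7 and out of reach of the metal. With both side chains equatorial (the 2,6-cis relation is already fixed by C6 and C10) the new C9 stereocentre is therefore set with its oxygen axial and cis to the C10 chain (9S), and the ring oxygen can act as a third donor on the same face. The step needs chemoselectivity for the C–Br bond over the aldehyde and over the α-alkoxy ketone of the product; the much faster reduction of the α-bromo ketone, the low temperature, the absence of HMPA and the small excess of reagent should secure it. The aldolate stays chelated to samarium until the buffered quench, which should suppress retro-aldol cleavage and β-elimination.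

Step 13
Reactants: 18 (2R,5S,6S)-2-{2-[(tert-butyldiphenylsilyl)oxy]ethyl}-5-hydroxy-6-[(2E)-pent-2-en-1-yl]oxan-3-one
Product: 19 (2R,5S,6S)-2-{2-[(tert-butyldiphenylsilyl)oxy]ethyl}-6-[(2E)-pent-2-en-1-yl]-5-[(triethylsilyl)oxy]oxan-3-one
Conditions: TESOTf, 2,6-lutidine, CH2Cl2, −78 °C
Reagents that add atoms: triethylsilyl trifluoromethanesulfonate, CC[Si](CC)(CC)OS(=O)(=O)C(F)(F)F
Why: Silylation of the β-hydroxy ketone with a silyl triflate and a hindered base at low temperature, conditions under which retro-aldol cleavage and β-elimination are not expected.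

Step 14
Reactants: 19 (2R,5S,6S)-2-{2-[(tert-butyldiphenylsilyl)oxy]ethyl}-6-[(2E)-pent-2-en-1-yl]-5-[(triethylsilyl)oxy]oxan-3-one
Product: 20 (2R,3R,5S,6S)-2-{2-[(tert-butyldiphenylsilyl)oxy]ethyl}-6-[(2E)-pent-2-en-1-yl]-5-[(triethylsilyl)oxy]oxan-3-ol
Conditions: L-Selectride, THF, −78 °C; then AcOH, −78 °C
Reagents that add atoms: none
Why: Reduction with a bulky trialkylborohydride; hydride enters along the equatorial direction because the axial face of C7 is shielded by the axial C9 silyloxy group, so the C7 hydroxyl is set axial and cis to the C6 chain (7R); the cold acidic quench avoids 1,3-silyl migration.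

Step 15
Reactants: 20 (2R,3R,5S,6S)-2-{2-[(tert-butyldiphenylsilyl)oxy]ethyl}-6-[(2E)-pent-2-en-1-yl]-5-[(triethylsilyl)oxy]oxan-3-ol
Product: 21 (2R,3R,5S,6S)-3-[(tert-butyldimethylsilyl)oxy]-2-{2-[(tert-butyldiphenylsilyl)oxy]ethyl}-6-[(2E)-pent-2-en-1-yl]-5-[(triethylsilyl)oxy]oxane
Conditions: TBSOTf, 2,6-lutidine, CH2Cl2, 0 °C
Reagents that add atoms: tert-butyldimethylsilyl trifluoromethanesulfonate, CC(C)(C)[Si](C)(C)OS(=O)(=O)C(F)(F)F
Why: Silylation of the hindered axial alcohol with the silyl triflate; the TBS ether is stable to the next four steps and cannot act as a neighbouring group at C9.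

Step 16
Reactants: 21 (2R,3R,5S,6S)-3-[(tert-butyldimethylsilyl)oxy]-2-{2-[(tert-butyldiphenylsilyl)oxy]ethyl}-6-[(2E)-pent-2-en-1-yl]-5-[(triethylsilyl)oxy]oxane
Product: 22 (2R,3R,5S,6S)-3-[(tert-butyldimethylsilyl)oxy]-2-{2-[(tert-butyldiphenylsilyl)oxy]ethyl}-6-[(2E)-pent-2-en-1-yl]oxan-5-ol
Conditions: HF·pyridine, pyridine, THF, 0 °C
Reagents that add atoms: none
Why: Selective desilylation; towards buffered HF·pyridine a TES ether is far more labile than the secondary TBS and the primary TBDPS ether.

Step 17
Reactants: 22 (2R,3R,5S,6S)-3-[(tert-butyldimethylsilyl)oxy]-2-{2-[(tert-butyldiphenylsilyl)oxy]ethyl}-6-[(2E)-pent-2-en-1-yl]oxan-5-ol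
Product: 23 (2R,3R,5R,6S)-3-[(tert-butyldimethylsilyl)oxy]-2-{2-[(tert-butyldiphenylsilyl)oxy]ethyl}-6-[(2E)-pent-2-en-1-yl]oxan-5-yl 4-nitrobenzoate
Conditions: 4-nitrobenzoic acid, PPh3, DIAD, toluene, 0 °C to rt
Reagents that add atoms: 4-nitrobenzoic acid, O=C(O)c1ccc(cc1)[N+](=O)[O-]
Why: Mitsunobu inversion; the axial oxyphosphonium group at C9 is displaced by the carboxylate from the unhindered equatorial direction, which turns the 9S carbinol into the 9R ester and relieves the 1,3-diaxial strain; the acidic 4-nitrobenzoic acid is the usual pronucleophile for hindered secondary alcohols.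

Step 18
Reactants: 23 (2R,3R,5R,6S)-3-[(tert-butyldimethylsilyl)oxy]-2-{2-[(tert-butyldiphenylsilyl)oxy]ethyl}-6-[(2E)-pent-2-en-1-yl]oxan-5-yl 4-nitrobenzoate
Product: 24 (2R,3R,5R,6S)-3-[(tert-butyldimethylsilyl)oxy]-2-{2-[(tert-butyldiphenylsilyl)oxy]ethyl}-6-[(2E)-pent-2-en-1-yl]oxan-5-ol
Conditions: K2CO3 (cat.), MeOH, rt
Reagents that add atoms: none
Why: Base-catalysed transesterification of the activated aryl ester; the silyl ethers and the alkene are inert.

Step 19
Reactants: 24 (2R,3R,5R,6S)-3-[(tert-butyldimethylsilyl)oxy]-2-{2-[(tert-butyldiphenylsilyl)oxy]ethyl}-6-[(2E)-pent-2-en-1-yl]oxan-5-ol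
Product: 25 (2R,3R,5S,6S)-5-bromo-3-[(tert-butyldimethylsilyl)oxy]-2-{2-[(tert-butyldiphenylsilyl)oxy]ethyl}-6-[(2E)-pent-2-en-1-yl]oxane
Conditions: CBr4, P(n-Oct)3, toluene, 70 °C
Reagents that add atoms: tetrabromomethane, BrC(Br)(Br)Br
Why: Appel-type bromination with inversion; bromide displaces the equatorial oxyphosphonium group at C9 from the axial direction and gives the 9S bromide cis to the C10 chain; an equatorial leaving group has no antiperiplanar hydrogen, which disfavours E2, and a trialkylphosphine in warm toluene is the usual choice for hindered carbinols next to an ether oxygen.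

Step 20
Reactants: 25 (2R,3R,5S,6S)-5-bromo-3-[(tert-butyldimethylsilyl)oxy]-2-{2-[(tert-butyldiphenylsilyl)oxy]ethyl}-6-[(2E)-pent-2-en-1-yl]oxane
Product: 26 (2R,3R,5S,6S)-5-bromo-2-(2-hydroxyethyl)-6-[(2E)-pent-2-en-1-yl]oxan-3-ol
Conditions: HF·pyridine, THF, rt
Reagents that add atoms: none
Why: Fluoride-induced cleavage of both silyl ethers under non-basic conditions, which should spare the axial bromide from elimination.

Step 21
Reactants: 26 (2R,3R,5S,6S)-5-bromo-2-(2-hydroxyethyl)-6-[(2E)-pent-2-en-1-yl]oxan-3-ol
Product: 27 2-[(1R,3R,4S,6S,8R,10S)-4,10-dibromo-3-ethyl-2,7-dioxabicyclo[4.2.2]decan-8-yl]ethan-1-ol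
Conditions: BDSB (Et2SBr·SbCl5Br), MeNO2, −25 to 0 °C
Reagents that add atoms: bromodiethylsulfonium bromopentachloroantimonate, CC[S+](Br)CC.Cl[Sb-](Cl)(Cl)(Cl)(Cl)Br
Why: Intramolecular bromoetherification in the 8-endo mode; the bromonium ion of the (12E)-alkene is opened by O7 at C13 in an anti fashion, which fixes the 12,13 relationship; the syn-diaxial O7/Br9 pair destabilises the chair so that the boat needed for bridging is within reach, attack at C13 should be preferred because C12 lies nearer to the electron-withdrawing C10–O and C9–Br bonds, and of the two tether twists the one that keeps C12 away from C9 and C13 away from C6 leads to 12S,13R.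

Step 22
Reactants: 27 2-[(1R,3R,4S,6S,8R,10S)-4,10-dibromo-3-ethyl-2,7-dioxabicyclo[4.2.2]decan-8-yl]ethan-1-ol
Product: 28 2-[(1R,3R,4S,6S,8R,10S)-4,10-dibromo-3-ethyl-2,7-dioxabicyclo[4.2.2]decan-8-yl]acetaldehyde
Conditions: Dess–Martin periodinane, CH2Cl2, 0 °C to rt
Reagents that add atoms: none
Why: Dess–Martin oxidation; the neutral conditions avoid β-elimination of the β-alkoxy aldehyde and leave both bromides untouched.

Step 23
Reactants: 28 2-[(1R,3R,4S,6S,8R,10S)-4,10-dibromo-3-ethyl-2,7-dioxabicyclo[4.2.2]decan-8-yl]acetaldehyde; 29 iodoform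
Product: 30 (1R,3R,4S,6S,8R,10S)-4,10-dibromo-3-ethyl-8-[(2E)-3-iodoprop-2-en-1-yl]-2,7-dioxabicyclo[4.2.2]decane
Conditions: CrCl2, 29, THF/dioxane, 0 °C to rt
Reagents that add atoms: none
Why: Takai olefination; the geminal dichromium species from 29 adds to the aldehyde and eliminates to the (E)-iodoalkene; chromium(II) in THF is not basic and does not reduce unactivated secondary alkyl bromides.

Step 24
Reactants: 30 (1R,3R,4S,6S,8R,10S)-4,10-dibromo-3-ethyl-8-[(2E)-3-iodoprop-2-en-1-yl]-2,7-dioxabicyclo[4.2.2]decane; 31 ethynyltrimethylsilane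
Product: 32 (1R,3R,4S,6S,8R,10S)-4,10-dibromo-3-ethyl-8-[(2E)-5-(trimethylsilyl)pent-2-en-4-yn-1-yl]-2,7-dioxabicyclo[4.2.2]decane
Conditions: 31, PdCl2(PPh3)2 (cat.), CuI (cat.), i-Pr2NH, THF, rt
Reagents that add atoms: none
Why: Sonogashira coupling of the alkenyl iodide with retention of the E geometry; oxidative addition to the C(sp2)–I bond is far faster than to the secondary alkyl bromides.

Step 25
Reactants: 32 (1R,3R,4S,6S,8R,10S)-4,10-dibromo-3-ethyl-8-[(2E)-5-(trimethylsilyl)pent-2-en-4-yn-1-yl]-2,7-dioxabicyclo[4.2.2]decane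
Product: 33 (1R,3R,4S,6S,8R,10S)-4,10-dibromo-3-ethyl-8-[(2E)-pent-2-en-4-yn-1-yl]-2,7-dioxabicyclo[4.2.2]decane
Conditions: K2CO3 (cat.), MeOH, 0 °C
Reagents that add atoms: none
Why: Protodesilylation of the alkynylsilane by methoxide; short exposure at 0 °C should not affect the bromides.

## Compound list

1 | 2-[(4S)-2,2-dimethyl-1,3-dioxolan-4-yl]ethan-1-ol | OCC[C@H]1COC(C)(C)O1 | starting material
2 | 2-[(4S)-2,2-dimethyl-1,3-dioxolan-4-yl]acetaldehyde | O=CC[C@H]1COC(C)(C)O1 | intermediate
3 | 1-phenyl-5-(propylsulfonyl)-1H-tetrazole | CCCS(=O)(=O)c1nnnn1-c1ccccc1 | starting material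
4 | (4S)-2,2-dimethyl-4-[(2E)-pent-2-en-1-yl]-1,3-dioxolane | CC/C=C/C[C@H]1COC(C)(C)O1 | intermediate
5 | (2S,4E)-hept-4-ene-1,2-diol | CC/C=C/C[C@H](O)CO | intermediate
6 | (4S)-2,2-dibutyl-4-[(2E)-pent-2-en-1-yl]-1,3,2-dioxastannolane | CC/C=C/C[C@H]1CO[Sn](CCCC)(CCCC)O1 | intermediate
7 | (2S,4E)-1-[(4-methoxybenzyl)oxy]hept-4-en-2-ol | CC/C=C/C[C@H](O)COCc1ccc(OC)cc1 | intermediate
8 | (3S)-3-hydroxyoxolan-2-one ((S)-α-hydroxy-γ-butyrolactone) | O=C1OCC[C@@H]1O | starting material
9 | (3S)-2-oxooxolan-3-yl trifluoromethanesulfonate | O=C1OCC[C@@H]1OS(=O)(=O)C(F)(F)F | intermediate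
10 | (3R)-3-{[(2S,4E)-1-[(4-methoxybenzyl)oxy]hept-4-en-2-yl]oxy}oxolan-2-one | O=C1OCC[C@H]1O[C@H](COCc2ccc(OC)cc2)C/C=C/CC | intermediate
11 | (2R)-4-hydroxy-N-methoxy-N-methyl-2-{[(2S,4E)-1-[(4-methoxybenzyl)oxy]hept-4-en-2-yl]oxy}butanamide | CON(C)C(=O)[C@@H](CCO)O[C@H](COCc1ccc(OC)cc1)C/C=C/CC | intermediate
12 | (2R)-4-[(tert-butyldiphenylsilyl)oxy]-N-methoxy-N-methyl-2-{[(2S,4E)-1-[(4-methoxybenzyl)oxy]hept-4-en-2-yl]oxy}butanamide | CON(C)C(=O)[C@@H](CCO[Si](c1ccccc1)(c1ccccc1)C(C)(C)C)O[C@H](COCc1ccc(OC)cc1)C/C=C/CC | intermediate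
13 | dibromomethane | BrCBr | starting material
14 | (3R)-1-bromo-5-[(tert-butyldiphenylsilyl)oxy]-3-{[(2S,4E)-1-[(4-methoxybenzyl)oxy]hept-4-en-2-yl]oxy}pentan-2-one | BrCC(=O)[C@@H](CCO[Si](c1ccccc1)(c1ccccc1)C(C)(C)C)O[C@H](COCc1ccc(OC)cc1)C/C=C/CC | intermediate
15 | (3R)-1-bromo-5-[(tert-butyldiphenylsilyl)oxy]-3-{[(2S,4E)-1-hydroxyhept-4-en-2-yl]oxy}pentan-2-one | BrCC(=O)[C@@H](CCO[Si](c1ccccc1)(c1ccccc1)C(C)(C)C)O[C@H](CO)C/C=C/CC | intermediate
16 | (2S,4E)-2-{[(3R)-1-bromo-5-[(tert-butyldiphenylsilyl)oxy]-2-oxopentan-3-yl]oxy}hept-4-enal | BrCC(=O)[C@@H](CCO[Si](c1ccccc1)(c1ccccc1)C(C)(C)C)O[C@H](C=O)C/C=C/CC | intermediate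
17 | diiodosamarium(III) enolate of 16 (C7–O–Sm, C7=C8) | C=C(O[Sm](I)I)[C@@H](CCO[Si](c1ccccc1)(c1ccccc1)C(C)(C)C)O[C@H](C=O)C/C=C/CC | intermediate
18 | (2R,5S,6S)-2-{2-[(tert-butyldiphenylsilyl)oxy]ethyl}-5-hydroxy-6-[(2E)-pent-2-en-1-yl]oxan-3-one | O=C1C[C@H](O)[C@H](C/C=C/CC)O[C@@H]1CCO[Si](c2ccccc2)(c2ccccc2)C(C)(C)C | intermediate
19 | (2R,5S,6S)-2-{2-[(tert-butyldiphenylsilyl)oxy]ethyl}-6-[(2E)-pent-2-en-1-yl]-5-[(triethylsilyl)oxy]oxan-3-one | O=C1C[C@H](O[Si](CC)(CC)CC)[C@H](C/C=C/CC)O[C@@H]1CCO[Si](c2ccccc2)(c2ccccc2)C(C)(C)C | intermediate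
20 | (2R,3R,5S,6S)-2-{2-[(tert-butyldiphenylsilyl)oxy]ethyl}-6-[(2E)-pent-2-en-1-yl]-5-[(triethylsilyl)oxy]oxan-3-ol | O[C@@H]1C[C@H](O[Si](CC)(CC)CC)[C@H](C/C=C/CC)O[C@@H]1CCO[Si](c2ccccc2)(c2ccccc2)C(C)(C)C | intermediate
21 | (2R,3R,5S,6S)-3-[(tert-butyldimethylsilyl)oxy]-2-{2-[(tert-butyldiphenylsilyl)oxy]ethyl}-6-[(2E)-pent-2-en-1-yl]-5-[(triethylsilyl)oxy]oxane | CC(C)(C)[Si](C)(C)O[C@@H]1C[C@H](O[Si](CC)(CC)CC)[C@H](C/C=C/CC)O[C@@H]1CCO[Si](c2ccccc2)(c2ccccc2)C(C)(C)C | intermediate
22 | (2R,3R,5S,6S)-3-[(tert-butyldimethylsilyl)oxy]-2-{2-[(tert-butyldiphenylsilyl)oxy]ethyl}-6-[(2E)-pent-2-en-1-yl]oxan-5-ol | CC(C)(C)[Si](C)(C)O[C@@H]1C[C@H](O)[C@H](C/C=C/CC)O[C@@H]1CCO[Si](c2ccccc2)(c2ccccc2)C(C)(C)C | intermediate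
23 | (2R,3R,5R,6S)-3-[(tert-butyldimethylsilyl)oxy]-2-{2-[(tert-butyldiphenylsilyl)oxy]ethyl}-6-[(2E)-pent-2-en-1-yl]oxan-5-yl 4-nitrobenzoate | CC(C)(C)[Si](C)(C)O[C@@H]1C[C@@H](OC(=O)c2ccc(cc2)[N+](=O)[O-])[C@H](C/C=C/CC)O[C@@H]1CCO[Si](c2ccccc2)(c2ccccc2)C(C)(C)C | intermediate
24 | (2R,3R,5R,6S)-3-[(tert-butyldimethylsilyl)oxy]-2-{2-[(tert-butyldiphenylsilyl)oxy]ethyl}-6-[(2E)-pent-2-en-1-yl]oxan-5-ol | CC(C)(C)[Si](C)(C)O[C@@H]1C[C@@H](O)[C@H](C/C=C/CC)O[C@@H]1CCO[Si](c2ccccc2)(c2ccccc2)C(C)(C)C | intermediate
25 | (2R,3R,5S,6S)-5-bromo-3-[(tert-butyldimethylsilyl)oxy]-2-{2-[(tert-butyldiphenylsilyl)oxy]ethyl}-6-[(2E)-pent-2-en-1-yl]oxane | CC(C)(C)[Si](C)(C)O[C@@H]1C[C@H](Br)[C@H](C/C=C/CC)O[C@@H]1CCO[Si](c2ccccc2)(c2ccccc2)C(C)(C)C | intermediate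
26 | (2R,3R,5S,6S)-5-bromo-2-(2-hydroxyethyl)-6-[(2E)-pent-2-en-1-yl]oxan-3-ol | O[C@@H]1C[C@H](Br)[C@H](C/C=C/CC)O[C@@H]1CCO | intermediate
27 | 2-[(1R,3R,4S,6S,8R,10S)-4,10-dibromo-3-ethyl-2,7-dioxabicyclo[4.2.2]decan-8-yl]ethan-1-ol | OCC[C@H]1O[C@H]2C[C@H](Br)[C@@H](CC)O[C@@H]1C[C@@H]2Br | intermediate
28 | 2-[(1R,3R,4S,6S,8R,10S)-4,10-dibromo-3-ethyl-2,7-dioxabicyclo[4.2.2]decan-8-yl]acetaldehyde | O=CC[C@H]1O[C@H]2C[C@H](Br)[C@@H](CC)O[C@@H]1C[C@@H]2Br | intermediate
29 | iodoform (triiodomethane) | IC(I)I | starting material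
30 | (1R,3R,4S,6S,8R,10S)-4,10-dibromo-3-ethyl-8-[(2E)-3-iodoprop-2-en-1-yl]-2,7-dioxabicyclo[4.2.2]decane | I/C=C/C[C@H]1O[C@H]2C[C@H](Br)[C@@H](CC)O[C@@H]1C[C@@H]2Br | intermediate
31 | ethynyltrimethylsilane | C#C[Si](C)(C)C | starting material
32 | (1R,3R,4S,6S,8R,10S)-4,10-dibromo-3-ethyl-8-[(2E)-5-(trimethylsilyl)pent-2-en-4-yn-1-yl]-2,7-dioxabicyclo[4.2.2]decane | C[Si](C)(C)C#C/C=C/C[C@H]1O[C@H]2C[C@H](Br)[C@@H](CC)O[C@@H]1C[C@@H]2Br | intermediate
33 | (1R,3R,4S,6S,8R,10S)-4,10-dibromo-3-ethyl-8-[(2E)-pent-2-en-4-yn-1-yl]-2,7-dioxabicyclo[4.2.2]decane | C#C/C=C/C[C@H]1O[C@H]2C[C@H](Br)[C@@H](CC)O[C@@H]1C[C@@H]2Br | target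

## Step count and least certain steps

Total step count: 25. Longest linear sequence: 24 steps (steps 1–4 and 6–25, from 1); step 5 is the one-step side branch from 8.

**Step 12 (key step).** Electron transfer may not stop at the C–Br bond: reduction of the aldehyde (ketyl, pinacol coupling) or of the α-alkoxy ketone in the product (cleavage of the C6–O bond) would compete. The closed chelate may also be less dominant than assumed, which would lower the facial selectivity at C9. A lower selectivity is tolerable, since the 9R carbinol is the configuration that step 17 produces anyway. As a fallback the enolate is made without a reductant. Starting from 12, methylmagnesium bromide gives methyl ketone F1. DDQ then frees hydroxy ketone F2, and Dess–Martin oxidation gives keto aldehyde F3. Soft enolisation of the methyl group with dicyclohexylboron chloride and triethylamine at −78 °C should be followed by closure of the boron enolate through the same bridged chair. Oxidative work-up returns to the route at 18.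

**Step 21.** The closure may take the 7-exo course (O7 to C12), the ring oxygen may intercept the bromonium ion, or the chair may not open fast enough; the facial preference argued from the tether twist may also be weak. The fallback replaces the irreversible bromonium opening by a reversible mercury(II) cyclisation followed by bromodemercuration. Starting from 26, mercury(II) trifluoroacetate and then aqueous potassium bromide give the alkylmercury bromide F4. Bromine in pyridine in the dark then replaces mercury by bromine with retention and returns to the route at 27.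

**Step 19.** Axial entry of bromide at C9 is slowed by the axial C7 silyloxy group on the same face. This gives time for participation of the ring oxygen (retention, or contraction to an oxolane) and for elimination. The fallback separates activation from displacement. Starting from 24, chloromethanesulfonyl chloride and 2,6-lutidine give chloromethanesulfonate F5. Tetrabutylammonium bromide in warm toluene displaces this small, non-ionising leaving group with inversion and returns to the route at 25.

**Step 6.** The alkoxide may act as a base (elimination to the butenolide, or α-deprotonation with loss of configuration at C6) or add to the lactone carbonyl instead of displacing the triflate. The fallback forms the C6–O bond by carbenoid O–H insertion. Starting from 7, rhodium(II) acetate and 3-diazooxolan-2-one F6 give 10 together with its C6 epimer F7. The two diastereomers are separated by chromatography and the route continues from 10.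

## Further compounds

F1 | step 12 | (3R)-5-[(tert-butyldiphenylsilyl)oxy]-3-{[(2S,4E)-1-[(4-methoxybenzyl)oxy]hept-4-en-2-yl]oxy}pentan-2-one | CC(=O)[C@@H](CCO[Si](c1ccccc1)(c1ccccc1)C(C)(C)C)O[C@H](COCc1ccc(OC)cc1)C/C=C/CC
F2 | step 12 | (3R)-5-[(tert-butyldiphenylsilyl)oxy]-3-{[(2S,4E)-1-hydroxyhept-4-en-2-yl]oxy}pentan-2-one | CC(=O)[C@@H](CCO[Si](c1ccccc1)(c1ccccc1)C(C)(C)C)O[C@H](CO)C/C=C/CC
F3 | step 12 | (2S,4E)-2-{[(3R)-5-[(tert-butyldiphenylsilyl)oxy]-2-oxopentan-3-yl]oxy}hept-4-enal | CC(=O)[C@@H](CCO[Si](c1ccccc1)(c1ccccc1)C(C)(C)C)O[C@H](C=O)C/C=C/CC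
F4 | step 21 | bromo{(1R,3R,4S,6S,8R,10S)-10-bromo-3-ethyl-8-(2-hydroxyethyl)-2,7-dioxabicyclo[4.2.2]decan-4-yl}mercury | OCC[C@H]1O[C@H]2C[C@H]([Hg]Br)[C@@H](CC)O[C@@H]1C[C@@H]2Br
F5 | step 19 | (2R,3R,5R,6S)-3-[(tert-butyldimethylsilyl)oxy]-2-{2-[(tert-butyldiphenylsilyl)oxy]ethyl}-6-[(2E)-pent-2-en-1-yl]oxan-5-yl chloromethanesulfonate | CC(C)(C)[Si](C)(C)O[C@@H]1C[C@@H](OS(=O)(=O)CCl)[C@H](C/C=C/CC)O[C@@H]1CCO[Si](c2ccccc2)(c2ccccc2)C(C)(C)C
F6 | step 6 | 3-diazooxolan-2-one | [N-]=[N+]=C1CCOC1=O
F7 | step 6 | (3S)-3-{[(2S,4E)-1-[(4-methoxybenzyl)oxy]hept-4-en-2-yl]oxy}oxolan-2-one | O=C1OCC[C@@H]1O[C@H](COCc2ccc(OC)cc2)C/C=C/CC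
A1 | alternative 1 | cis-2,8-disubstituted 9Z-oxocene (6R,7R,12R,13R in chain numbering) with 12-O-triisopropylsilyl, 6-O-(naphthalen-2-ylmethyl) and 4-O-tert-butyldiphenylsilyl groups | CC[C@H]1O[C@@H]([C@H](OCc2ccc3ccccc3c2)CCO[Si](c2ccccc2)(c2ccccc2)C(C)(C)C)C/C=C\C[C@H]1O[Si](C(C)C)(C(C)C)C(C)C
A2 | alternative 2 | bridged bicyclic enol ether with C12=C13 (6R,7R,9R,10S in chain numbering), 9-O-benzyl and 4-O-triisopropylsilyl groups | CCC1=CC[C@@H]2O[C@H](CCO[Si](C(C)C)(C(C)C)C(C)C)[C@H](O1)C[C@H]2OCc3ccccc3
A3 | alternative 3 | (2R,6S)-2-{2-[(tert-butyldiphenylsilyl)oxy]ethyl}-6-hydroxy-6-[(2E)-pent-2-en-1-yl]-2H-pyran-3(6H)-one | O=C1C=C[C@](O)(C/C=C/CC)O[C@@H]1CCO[Si](c2ccccc2)(c2ccccc2)C(C)(C)C
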